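**Retrosynthetic overview**
- Depside ester C–O bond: ring A salicylic acid plus ring B phenol-aldehyde; the ring B aldehyde is a masked carboxylic acid, oxidised in the last step.
- Ring A acid: from symmetric 2-chloro-1,3-dimethoxy-5-propylbenzene by directed lithiation/CO2, then cleavage of the ortho methyl ether. Chlorine is placed between the two oxygens by an earlier directed lithiation.
- Ring B aldehyde: Vilsmeier formylation of 5-propylresorcinol.
- Key C–C bond (aryl–CH2 of the propyl chain, serving both halves): 1-bromo-3,5-dimethoxybenzene plus propanal, whose normally electrophilic C1 is used as an n-propyl carbanion equivalent through its N–H hydrazone (nickel-catalysed, loss of N2).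
- No ring is constructed; both benzene rings are bought as the same aryl bromide.

Assumption: the target has no stereocentre or other stereogenic element, so "single enantiomer" imposes no stereochemical task and the SMILES is taken as drawn.

**Route**

Step 1
Reactants: 1 1-bromo-3,5-dimethoxybenzene; 2 propanal; 3 hydrazine monohydrate
Product: 5 1,3-dimethoxy-5-propylbenzene, via propanal hydrazone 4 (not isolated)
Conditions: 2 + 3, THF, rt, 1 h; then 1, Ni(cod)2 (10 mol %), PMe3 (20 mol %), DBU, 4 Å MS, THF, 50 °C
Reagents that add atoms: none
Why: Proposed new method: the closest known reaction type is the nickel-catalysed denitrogenative cross-coupling of aryl halides with N-unsubstituted aldehyde hydrazones (Wolff–Kishner-type carbanion equivalents, established mainly for aromatic aldehydes), here extended to an aliphatic aldehyde, in which oxidative addition of 1 to zerovalent nickel, DBU-assisted N–H deprotonation to an N-bound hydrazonide, loss of N2 with transfer of the former carbonyl carbon to nickel and C–C reductive elimination let the normally electrophilic C1 of propanal act as an n-propyl anion toward the electrophilic aryl carbon, the small PMe3 ligand being expected to favour reductive elimination over β-hydride loss.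

Step 2
Reactants: 5 1,3-dimethoxy-5-propylbenzene
Product: 7 2-chloro-1,3-dimethoxy-5-propylbenzene, via aryllithium 6 (not isolated)
Conditions: n-BuLi, THF, 0 °C to rt; then C2Cl6, −78 °C to rt
Reagents that add atoms: hexachloroethane, ClC(Cl)(Cl)C(Cl)(Cl)Cl
Why: Directed ortho-metalation removes the most acidic, doubly coordinated C–H between the two methoxy groups, and the aryllithium is chlorinated by C2Cl6, which fixes chlorine between the oxygens without regioisomers.

Step 3
Reactants: 7 2-chloro-1,3-dimethoxy-5-propylbenzene
Product: 9 3-chloro-2,4-dimethoxy-6-propylbenzoic acid, via aryllithium 8 (not isolated)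
Conditions: s-BuLi, TMEDA, THF, −78 °C; then CO2; then aq. HCl
Reagents that add atoms: carbon dioxide, O=C=O
Why: A second directed ortho-metalation followed by carboxylation can give only one acid, because the two remaining aromatic C–H bonds of symmetric 7 are equivalent and each ortho to a methoxy group, and the chlorine is meta to the lithiated carbon so no benzyne can form.

Step 4
Reactants: 9 3-chloro-2,4-dimethoxy-6-propylbenzoic acid
Product: 10 3-chloro-2-hydroxy-4-methoxy-6-propylbenzoic acid
Conditions: BCl3 (2.5 equiv), CH2Cl2, −78 to 0 °C; then H2O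
Reagents that add atoms: none
Why: Chelation-controlled Lewis-acid ether cleavage, in which BCl3 bound at the carboxyl group cleaves only the ortho methoxy group and leaves the 4-methoxy group, the aryl chloride and the propyl chain untouched.

Step 5
Reactants: 5 1,3-dimethoxy-5-propylbenzene
Product: 11 5-propylbenzene-1,3-diol
Conditions: BBr3 (2.5 equiv), CH2Cl2, −78 °C to rt; then H2O
Reagents that add atoms: none
Why: Exhaustive BBr3 demethylation of aryl methyl ethers (bromide attack on the methyl of the O–B adduct), with no other sensitive group in 5.

Step 6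
Reactants: 11 5-propylbenzene-1,3-diol
Product: 13 2,4-dihydroxy-6-propylbenzaldehyde, via iminium chloride 12 (not isolated)
Conditions: POCl3, DMF, 0 °C to rt; then H2O, 50 °C
Reagents that add atoms: N,N-dimethylformamide, CN(C)C=O; water, O
Why: Vilsmeier–Haack formylation attacks the position para to one hydroxyl and ortho to the other (both such positions are equivalent) in preference to the hindered site between the hydroxyls, and hydrolysis of the iminium salt releases the aldehyde.

Step 7
Reactants: 10 3-chloro-2-hydroxy-4-methoxy-6-propylbenzoic acid; 13 2,4-dihydroxy-6-propylbenzaldehyde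
Product: 15 4-formyl-3-hydroxy-5-propylphenyl 3-chloro-2-hydroxy-4-methoxy-6-propylbenzoate, via mixed anhydride 14 (not isolated)
Conditions: (CF3CO)2O, toluene, rt
Reagents that add atoms: none
Why: Depside esterification through the mixed trifluoroacetic anhydride acylates the free, more nucleophilic 4-OH of 13, while the 2-OH groups of both partners are hindered and hydrogen-bonded to their ortho carbonyls.

Step 8
Reactants: 15 4-formyl-3-hydroxy-5-propylphenyl 3-chloro-2-hydroxy-4-methoxy-6-propylbenzoate
Product: 16 3-chlorodivaricatic acid, 4-[(3-chloro-2-hydroxy-4-methoxy-6-propylbenzoyl)oxy]-2-hydroxy-6-propylbenzoic acid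
Conditions: NaClO2, H2NSO3H, dioxane–H2O, 0 °C to rt
Reagents that add atoms: sodium chlorite, [Na+].[O-]Cl=O
Why: Lindgren–Pinnick oxidation converts the aldehyde to the acid under mildly acidic conditions that spare the aryl ester, and sulfamic acid scavenges HOCl so the electron-rich rings are not chlorinated.

**Compound list**

1 | 1-bromo-3,5-dimethoxybenzene | COc1cc(Br)cc(OC)c1 | starting material
2 | propanal | CCC=O | starting material
3 | hydrazine monohydrate | NN.O | starting material
4 | propanal hydrazone ((E)-propylidenehydrazine), not isolated | CC/C=N/N | intermediate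
5 | 1,3-dimethoxy-5-propylbenzene | CCCc1cc(OC)cc(OC)c1 | intermediate
6 | (2,6-dimethoxy-4-propylphenyl)lithium, not isolated | CCCc1cc(OC)c([Li])c(OC)c1 | intermediate
7 | 2-chloro-1,3-dimethoxy-5-propylbenzene | CCCc1cc(OC)c(Cl)c(OC)c1 | intermediate
8 | (3-chloro-2,4-dimethoxy-6-propylphenyl)lithium, not isolated | CCCc1cc(OC)c(Cl)c(OC)c1[Li] | intermediate
9 | 3-chloro-2,4-dimethoxy-6-propylbenzoic acid | CCCc1cc(OC)c(Cl)c(OC)c1C(=O)O | intermediate
10 | 3-chloro-2-hydroxy-4-methoxy-6-propylbenzoic acid | CCCc1cc(OC)c(Cl)c(O)c1C(=O)O | intermediate
11 | 5-propylbenzene-1,3-diol (5-propylresorcinol) | CCCc1cc(O)cc(O)c1 | intermediate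
12 | N-[(2,4-dihydroxy-6-propylphenyl)methylidene]-N-methylmethanaminium chloride, not isolated | CCCc1cc(O)cc(O)c1C=[N+](C)C.[Cl-] | intermediate
13 | 2,4-dihydroxy-6-propylbenzaldehyde | CCCc1cc(O)cc(O)c1C=O | intermediate
14 | 3-chloro-2-hydroxy-4-methoxy-6-propylbenzoic trifluoroacetic anhydride, not isolated | CCCc1cc(OC)c(Cl)c(O)c1C(=O)OC(=O)C(F)(F)F | intermediate
15 | 4-formyl-3-hydroxy-5-propylphenyl 3-chloro-2-hydroxy-4-methoxy-6-propylbenzoate | CCCc1cc(OC(=O)c2c(CCC)cc(OC)c(Cl)c2O)cc(O)c1C=O | intermediate
16 | 3-chlorodivaricatic acid | CCCc1cc(OC(=O)c2c(CCC)cc(OC)c(Cl)c2O)cc(O)c1C(=O)O | target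

**Step count and risks**

Total step count: 8. Longest linear sequence: 6 steps (steps 1, 2, 3, 4, 7, 8).

Steps most likely to fail:

Step 1. An aliphatic N–H hydrazone may form the azine, and an n-propyl–nickel intermediate may lose a β-hydride (giving 1,3-dimethoxybenzene or the isopropyl isomer). The fallback sets out from 1 and 2 and comes back at 5. Propanal is condensed with TsNHNH2 (MeOH, rt) to propanal N-tosylhydrazone F1. F1 is coupled with 1 using Pd2(dba)3, XPhos and LiOtBu in dioxane at 90 °C (Barluenga coupling: the diazoalkane formed in the flask is still a nucleophilic, carbonyl-derived carbon that adds to the aryl–palladium species, followed by carbene insertion and β-hydride elimination). This gives (E)-1,3-dimethoxy-5-(prop-1-en-1-yl)benzene F2, and hydrogenation (H2, Pd/C, EtOAc) gives 5.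

Step 3. The lithiation site is flanked by the propyl chain, so metalation may be slow or compete with benzylic deprotonation. The fallback sets out from 7 and comes back at 9, replacing deprotonation by electrophilic aromatic substitution. Rieche formylation (Cl2CHOMe, TiCl4, CH2Cl2, 0 °C) at the only free, methoxy-activated position gives 3-chloro-2,4-dimethoxy-6-propylbenzaldehyde F3. Oxidation with NaClO2 and H2NSO3H in aqueous dioxane gives 9.

Step 7. The acid is doubly ortho-substituted and carries a free phenol, so the anhydride coupling may be slow or unselective. The fallback sets out from 9 (before step 4) and comes back at 15. Acid 9 is converted with (COCl)2 and catalytic DMF in CH2Cl2 into 3-chloro-2,4-dimethoxy-6-propylbenzoyl chloride F4. F4 acylates the more acidic 4-OH of 13 (K2CO3, acetone, rt) to give 4-formyl-3-hydroxy-5-propylphenyl 3-chloro-2,4-dimethoxy-6-propylbenzoate F5. BCl3 (CH2Cl2, −78 to 0 °C) then cleaves only the methoxy group ortho to the ester carbonyl and gives 15.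

**Further compounds**

F1 | step 1 | propanal N-tosylhydrazone | CC/C=N/NS(=O)(=O)c1ccc(C)cc1
F2 | step 1 | (E)-1,3-dimethoxy-5-(prop-1-en-1-yl)benzene | C/C=C/c1cc(OC)cc(OC)c1
F3 | step 3 | 3-chloro-2,4-dimethoxy-6-propylbenzaldehyde | CCCc1cc(OC)c(Cl)c(OC)c1C=O
F4 | step 7 | 3-chloro-2,4-dimethoxy-6-propylbenzoyl chloride | CCCc1cc(OC)c(Cl)c(OC)c1C(=O)Cl
F5 | step 7 | 4-formyl-3-hydroxy-5-propylphenyl 3-chloro-2,4-dimethoxy-6-propylbenzoate | CCCc1cc(OC(=O)c2c(CCC)cc(OC)c(Cl)c2OC)cc(O)c1C=O
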